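Numbering: ring A is the cyclohexenone, with C1 (C=O), C2 (C–CH3), C3 (bears side chain C1'–C5'), C4 (CH2), C5 (CHOH) and C6 (C(CH3)–O); ring B is the orsellinate arene.
Cuts, in order: the C6–O acyl bond to ring B, then C4–C5 of ring A, then C2–CH3, C1–C2 and C1'–C2'.
Enabling feature: in ring A the C5 carbinol is homoallylic to C2=C3 and lies β to the C1 ketone across fully substituted C6. This is the retron of a carbonyl-ene union between a C3=C4H2 exocyclic methylene and a C5 aldehyde that has no α-hydrogen.
Forward: the chain is joined at C1'–C2' (dithiane alkylation), C1–C2 (allylzinc addition) and C2–CH3 (dienolate methylation). Ring A, the only ring made, closes at C4–C5, and ring B is bought and attached last as the C6 ester.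
Stereochemistry: C6 comes from (R)-2-methylglycidol (its CH2OH arm becomes C5, its epoxide CH2 becomes C1, and its C–O bond is never broken). C5 is set in the ring closure under control of C6 (5,6-trans).
Key step: step 12

Assumption: the epimer mixtures at C1 (14) and C2 (17 to 20) are carried forward unseparated, because both centres become trigonal before ring A is finished.

Step 1
Reactants: 1 butanal
Product: 2 2-propyl-1,3-dithiane
Conditions: HS(CH2)3SH, BF3·OEt2 (cat.), CH2Cl2, 0 °C → rt
Reagents that add atoms: propane-1,3-dithiol, SCCCS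
Why: Lewis-acid-catalysed dithioacetalisation of an unhindered aldehyde is routine, and it turns the future C2' carbonyl carbon into an acyl-anion equivalent (Corey–Seebach umpolung).

Step 2
Reactants: 2 2-propyl-1,3-dithiane; 3 3-chloro-2-(chloromethyl)prop-1-ene
Product: 5 2-[2-(chloromethyl)prop-2-en-1-yl]-2-propyl-1,3-dithiane, via 2-lithio-2-propyl-1,3-dithiane 4 (not isolated)
Conditions: n-BuLi, THF, −30 °C; cannulated into 3 (3 equiv), THF, −78 → 0 °C
Reagents that add atoms: none
Why: In this Corey–Seebach alkylation SN2 and SN2' attack on the symmetrical bis-allylic dichloride give the same product, and inverse addition into an excess of 3 holds back a second alkylation.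

Step 3
Reactants: 6 (R)-2-methylglycidol
Product: 8 (S)-2-{[(4-methoxybenzyl)oxy]methyl}-2-methyloxirane, via sodium alkoxide 7 (not isolated)
Conditions: NaH, THF/DMF, 0 °C; 4-MeOC6H4CH2Cl, n-Bu4NI (cat.), 0 °C → rt
Reagents that add atoms: 4-methoxybenzyl chloride, COc1ccc(CCl)cc1
Why: This Williamson etherification fixes the CH2OH arm as the future C5 with a group that cannot migrate; the Payne rearrangement open to 7 is degenerate and returns the same enantiomer, so C6 is unaffected (the descriptor changes only through ligand priorities).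

Step 4
Reactants: 8 (S)-2-{[(4-methoxybenzyl)oxy]methyl}-2-methyloxirane
Product: 9 (S)-3-[(4-methoxybenzyl)oxy]-2-methylpropane-1,2-diol
Conditions: KOH, DMSO/H2O, 80 °C
Reagents that add atoms: water (delivered as hydroxide), O
Why: Under basic conditions hydroxide opens the epoxide by SN2 attack at the unsubstituted carbon only, so the C6–O bond is kept and the configuration retained; acid is avoided because it would direct attack to the tertiary carbon.

Step 5
Reactants: 9 (S)-3-[(4-methoxybenzyl)oxy]-2-methylpropane-1,2-diol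
Product: 10 (R)-1-[(4-methoxybenzyl)oxy]-2-methyl-2,3-bis(triethylsilyloxy)propane
Conditions: Et3SiOTf, 2,6-lutidine, CH2Cl2, −78 → 0 °C
Reagents that add atoms: triethylsilyl trifluoromethanesulfonate, CC[Si](CC)(CC)OS(=O)(=O)C(F)(F)F
Why: Silyl triflate with lutidine is strong enough to silylate the tertiary C6 hydroxyl, and the primary silyl ether formed alongside is the handle for step 6.

Step 6
Reactants: 10 (R)-1-[(4-methoxybenzyl)oxy]-2-methyl-2,3-bis(triethylsilyloxy)propane
Product: 12 (R)-3-[(4-methoxybenzyl)oxy]-2-methyl-2-(triethylsilyloxy)propanal, via alkoxysulfonium chloride 11 (not isolated)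
Conditions: (COCl)2, DMSO, CH2Cl2, −78 → −40 °C; Et3N, −78 → 0 °C
Reagents that add atoms: none
Why: In a Swern oxidation run directly on the silyl ether, the activated DMSO reagent takes off only the primary triethylsilyl group and oxidises that position in the same flask (a known selective deprotection–oxidation); the tertiary silyl ether and the PMB ether remain, and the aldehyde has no α-hydrogen to lose.

Step 7
Reactants: 5 2-[2-(chloromethyl)prop-2-en-1-yl]-2-propyl-1,3-dithiane; 12 (R)-3-[(4-methoxybenzyl)oxy]-2-methyl-2-(triethylsilyloxy)propanal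
Product: 14 (2R)-1-[(4-methoxybenzyl)oxy]-2-methyl-5-[(2-propyl-1,3-dithian-2-yl)methyl]-2-(triethylsilyloxy)hex-5-en-3-ol (both epimers at the carbinol = ring C1), via allylzinc chloride 13 (not isolated)
Conditions: Zn dust, LiCl, THF, 25 °C; then 12, −78 → 0 °C; aq. NH4Cl
Reagents that add atoms: none
Why: Zinc inserts into allylic chlorides in the presence of LiCl with little homocoupling, and this Barbier-type allylzinc addition is fast even with α-quaternary aldehydes and tolerates thioacetal, silyl and benzyl ethers; the C1 carbinol centre forms without control, which is harmless because it is oxidised next.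

Step 8
Reactants: 14 homoallylic alcohol (C1 epimers)
Product: 15 (R)-1-[(4-methoxybenzyl)oxy]-2-methyl-5-[(2-propyl-1,3-dithian-2-yl)methyl]-2-(triethylsilyloxy)hex-5-en-3-one
Conditions: Dess–Martin periodinane (1.2 equiv), pyridine, CH2Cl2, 0 °C
Reagents that add atoms: none
Why: The pyridine-buffered Dess–Martin oxidation is neutral and fast, so the β,γ-unsaturated ketone should form without the alkene moving into conjugation and before the anhydrous reagent attacks sulfur.

Step 9
Reactants: 15 β,γ-unsaturated ketone
Product: 17 (2R)-1-[(4-methoxybenzyl)oxy]-2,4-dimethyl-5-[(2-propyl-1,3-dithian-2-yl)methyl]-2-(triethylsilyloxy)hex-5-en-3-one (both epimers at C4 = ring C2), via lithium dienolate 16 (not isolated)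
Conditions: LiN(SiMe3)2 (1.05 equiv), THF/DMPU, −78 °C; MeI, −78 → −40 °C; AcOH quench at −78 °C
Reagents that add atoms: iodomethane, CI
Why: Only C2 can be deprotonated because C6 carries no hydrogen, and alkylation of the extended dienolate takes place at its α-carbon (the normal regiochemistry of dienolate alkylation), which leaves the C3=C4H2 methylene in place; the C2 configuration does not matter.

Step 10
Reactants: 17 C2-methyl ketone (C2 epimers)
Product: 18 (2R)-1-hydroxy-2,4-dimethyl-5-[(2-propyl-1,3-dithian-2-yl)methyl]-2-(triethylsilyloxy)hex-5-en-3-one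
Conditions: DDQ (1.2 equiv), CH2Cl2/pH 7 buffer, 0 °C
Reagents that add atoms: none
Why: Oxidative PMB cleavage is selective for the electron-rich benzyl ether and is commonly run beside dialkyl dithianes, silyl ethers and unactivated alkenes at 0 °C; the buffer keeps the medium neutral, so neither the alkene nor the silyl group should shift.

Step 11
Reactants: 18 C5 alcohol (C2 epimers)
Product: 19 (2R)-2,4-dimethyl-3-oxo-5-[(2-propyl-1,3-dithian-2-yl)methyl]-2-(triethylsilyloxy)hex-5-enal (3-methylene keto aldehyde; C2 epimers)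
Conditions: Dess–Martin periodinane, pyridine, CH2Cl2, 0 °C → rt; short filtration, used at once
Reagents that add atoms: none
Why: The Dess–Martin oxidation delivers the β-keto aldehyde under base-free, nucleophile-free conditions, so deformylation and alkene migration are avoided, and C6 is safe because it has no hydrogen.

Step 12
Reactants: 19 3-methylene keto aldehyde (C2 epimers)
Product: 21 (5S,6R)-5-hydroxy-2,6-dimethyl-3-[(2-propyl-1,3-dithian-2-yl)methyl]-6-(triethylsilyloxy)cyclohex-2-en-1-one, via exocyclic-alkene ene adduct 20 (not isolated)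
Conditions: Me2AlCl (1.1 equiv), CH2Cl2, −78 → −40 °C; 1 M HCl quench; crude 20, 1,8-diazabicyclo[5.4.0]undec-7-ene (DBU, 0.2 equiv), CH2Cl2, 0 °C → rt
Reagents that add atoms: none
Why: The aluminium reagent binds the exposed C5 aldehyde in preference to the flanked C1 ketone, C4 (the CH2 end of the alkene) bonds to C5 while an allylic hydrogen moves to oxygen (from C1' in the concerted path, from C2 if a C3 cation intervenes), and the resulting complex loses methane to give an aluminium alkoxide, which leaves no proton source in the flask. The closest known reaction is the Lewis-acid-promoted type 2 intramolecular carbonyl-ene cyclisation of aldehydes onto 1,1-disubstituted alkenes, an established route to 3-alkylidenecyclohexanols. Ring A closes as a six-membered carbocycle, 6-exo-trig at the carbonyl carbon, with both alkene carbons C3 and C4 becoming ring members because the tether starts at the central ene carbon C3. The new C5 centre is governed by C6: in the chair-like bicyclic transition state the aldehyde oxygen is axial so that it reaches the allylic hydrogen, and C6 places its methyl equatorial and its silyloxy group axial and anti to the C5–O dipole, which should give the 5,6-trans (5S,6R) array. The step needs non-chelated activation and an alkene that stays at C3=C4 until the bond is made, and both are secured by about one equivalent of a monodentate aluminium reagent, the weakly donating bulky silyl ether, the low temperature and the absence of protic acid. DBU then moves the exocyclic or β,γ alkene (and eliminates any C3 chloride from a Prins-type leak) to the tetrasubstituted conjugated C2=C3 position, which also removes the C2 epimers.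

Step 13
Reactants: 21 C5 hydroxy enone with C6 silyl ether
Product: 22 (5S,6R)-5,6-dihydroxy-2,6-dimethyl-3-[(2-propyl-1,3-dithian-2-yl)methyl]cyclohex-2-en-1-one
Conditions: HF·pyridine, pyridine, THF, 0 °C → rt
Reagents that add atoms: none
Why: Fluoride desilylation under mildly acidic conditions removes the single silyl group wherever it sits (partial O-to-O migration under DBU would not matter), and no alkoxide forms that could start a retro-aldol or α-ketol shift.

Step 14
Reactants: 22 trans-diol
Product: 23 (5S,6R)-6-hydroxy-2,6-dimethyl-3-[(2-propyl-1,3-dithian-2-yl)methyl]-5-(triethylsilyloxy)cyclohex-2-en-1-one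
Conditions: Et3SiCl (1.2 equiv), imidazole, CH2Cl2, 0 °C
Reagents that add atoms: chlorotriethylsilane, CC[Si](Cl)(CC)CC
Why: Chlorosilane with imidazole discriminates sharply between a secondary and a tertiary alcohol, so only C5–OH is covered and C6–OH remains the one free hydroxyl.

Step 15
Reactants: 24 orsellinic acid
Product: 25 tert-butyldimethylsilyl 2,4-bis[(tert-butyldimethylsilyl)oxy]-6-methylbenzoate
Conditions: t-BuMe2SiCl (3.5 equiv), imidazole, DMF, rt
Reagents that add atoms: tert-butyldimethylsilyl chloride, CC(C)(C)[Si](C)(C)Cl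
Why: Exhaustive silylation at room temperature (no heating, so no decarboxylation) masks both phenols with groups that leave in the final fluoride step, and it gives a silyl ester that is a direct acid chloride precursor.

Step 16
Reactants: 23 C6 alcohol; 25 persilylated orsellinate
Product: 27 (1R,6S)-1,3-dimethyl-2-oxo-4-[(2-propyl-1,3-dithian-2-yl)methyl]-6-(triethylsilyloxy)cyclohex-3-en-1-yl 2,4-bis[(tert-butyldimethylsilyl)oxy]-6-methylbenzoate, via aroyl chloride 26 (not isolated)
Conditions: 25, (COCl)2, DMF (HCONMe2, cat.), CH2Cl2, 0 °C → rt, concentrate; then 23, 4-(dimethylamino)pyridine (DMAP), Et3N, toluene, 60 °C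
Reagents that add atoms: none
Why: Silyl esters are converted into acid chlorides by oxalyl chloride and catalytic DMF under neutral conditions, and DMAP-promoted acyl transfer then acylates the only free hydroxyl without forming the C6 alkoxide, which would invite silyl migration from C5 or an α-ketol shift.

Step 17
Reactants: 27 protected ester with dithiane
Product: 28 (1R,6S)-1,3-dimethyl-2-oxo-4-(2-oxopentyl)-6-(triethylsilyloxy)cyclohex-3-en-1-yl 2,4-bis[(tert-butyldimethylsilyl)oxy]-6-methylbenzoate
Conditions: MeI, CaCO3, MeCN/H2O (9:1), 40 °C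
Reagents that add atoms: water, O
Why: In alkylative dithiane hydrolysis S-methylation makes sulfur a leaving group and water delivers the carbonyl oxygen; the method is non-oxidising, so the electron-rich arene and the enone are left alone, and CaCO3 takes up HI without enolising the newly freed vinylogous β-diketone.

Step 18
Reactants: 28 tris-silyl ether
Product: 29 talarophilone, (1R,6S)-6-hydroxy-1,3-dimethyl-2-oxo-4-(2-oxopentyl)cyclohex-3-en-1-yl 2,4-dihydroxy-6-methylbenzoate
Conditions: HF·pyridine, THF, 0 °C → rt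
Reagents that add atoms: none
Why: Global fluoride desilylation in an acidic rather than basic medium frees C5–OH and both phenols without an alkoxide, so the aroyl group should not move from C6 to C5 and the C1' methylene is not deprotonated.

Compound list
1 | butanal | CCCC=O | starting material
2 | 2-propyl-1,3-dithiane | CCCC1SCCCS1 | intermediate
3 | 3-chloro-2-(chloromethyl)prop-1-ene | C=C(CCl)CCl | starting material
4 | 2-lithio-2-propyl-1,3-dithiane (not isolated) | [Li]C1(CCC)SCCCS1 | intermediate
5 | 2-[2-(chloromethyl)prop-2-en-1-yl]-2-propyl-1,3-dithiane | CCCC1(CC(=C)CCl)SCCCS1 | intermediate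
6 | (R)-2-methylglycidol | C[C@@]1(CO)CO1 | starting material
7 | sodium alkoxide of 6 (not isolated) | C[C@@]1(C[O-])CO1.[Na+] | intermediate
8 | (S)-2-{[(4-methoxybenzyl)oxy]methyl}-2-methyloxirane | C[C@@]1(COCc2ccc(OC)cc2)CO1 | intermediate
9 | (S)-3-[(4-methoxybenzyl)oxy]-2-methylpropane-1,2-diol | OC[C@](C)(O)COCc1ccc(OC)cc1 | intermediate
10 | (R)-1-[(4-methoxybenzyl)oxy]-2-methyl-2,3-bis(triethylsilyloxy)propane | CC[Si](CC)(CC)OC[C@](C)(O[Si](CC)(CC)CC)COCc1ccc(OC)cc1 | intermediate
11 | dimethyl(alkoxy)sulfonium chloride of the C1 arm (not isolated) | C[S+](C)OC[C@](C)(O[Si](CC)(CC)CC)COCc1ccc(OC)cc1.[Cl-] | intermediate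
12 | (R)-3-[(4-methoxybenzyl)oxy]-2-methyl-2-(triethylsilyloxy)propanal | O=C[C@](C)(O[Si](CC)(CC)CC)COCc1ccc(OC)cc1 | intermediate
13 | {2-[(2-propyl-1,3-dithian-2-yl)methyl]prop-2-en-1-yl}zinc chloride (not isolated) | CCCC1(CC(=C)C[Zn]Cl)SCCCS1 | intermediate
14 | (2R)-1-[(4-methoxybenzyl)oxy]-2-methyl-5-[(2-propyl-1,3-dithian-2-yl)methyl]-2-(triethylsilyloxy)hex-5-en-3-ol (carbinol epimers) | CCCC1(CC(=C)CC(O)[C@](C)(O[Si](CC)(CC)CC)COCc2ccc(OC)cc2)SCCCS1 | intermediate
15 | (R)-1-[(4-methoxybenzyl)oxy]-2-methyl-5-[(2-propyl-1,3-dithian-2-yl)methyl]-2-(triethylsilyloxy)hex-5-en-3-one | CCCC1(CC(=C)CC(=O)[C@](C)(O[Si](CC)(CC)CC)COCc2ccc(OC)cc2)SCCCS1 | intermediate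
16 | lithium dienolate of 15 (not isolated) | [Li+].CCCC1(CC(=C)C=C([O-])[C@](C)(O[Si](CC)(CC)CC)COCc2ccc(OC)cc2)SCCCS1 | intermediate
17 | (2R)-1-[(4-methoxybenzyl)oxy]-2,4-dimethyl-5-[(2-propyl-1,3-dithian-2-yl)methyl]-2-(triethylsilyloxy)hex-5-en-3-one (ring C2 epimers) | CCCC1(CC(=C)C(C)C(=O)[C@](C)(O[Si](CC)(CC)CC)COCc2ccc(OC)cc2)SCCCS1 | intermediate
18 | (2R)-1-hydroxy-2,4-dimethyl-5-[(2-propyl-1,3-dithian-2-yl)methyl]-2-(triethylsilyloxy)hex-5-en-3-one (ring C2 epimers) | CCCC1(CC(=C)C(C)C(=O)[C@](C)(O[Si](CC)(CC)CC)CO)SCCCS1 | intermediate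
19 | (2R)-2,4-dimethyl-3-oxo-5-[(2-propyl-1,3-dithian-2-yl)methyl]-2-(triethylsilyloxy)hex-5-enal (ring C2 epimers; ene precursor) | CCCC1(CC(=C)C(C)C(=O)[C@](C)(O[Si](CC)(CC)CC)C=O)SCCCS1 | intermediate
20 | (5S,6R)-5-hydroxy-2,6-dimethyl-3-[(2-propyl-1,3-dithian-2-yl)methylidene]-6-(triethylsilyloxy)cyclohexan-1-one (C2 epimers; E/Z; not isolated) | CCCC1(SCCCS1)C=C2C(C)C(=O)[C@](C)(O[Si](CC)(CC)CC)[C@@H](O)C2 | intermediate
21 | (5S,6R)-5-hydroxy-2,6-dimethyl-3-[(2-propyl-1,3-dithian-2-yl)methyl]-6-(triethylsilyloxy)cyclohex-2-en-1-one | CCCC1(SCCCS1)CC2=C(C)C(=O)[C@](C)(O[Si](CC)(CC)CC)[C@@H](O)C2 | intermediate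
22 | (5S,6R)-5,6-dihydroxy-2,6-dimethyl-3-[(2-propyl-1,3-dithian-2-yl)methyl]cyclohex-2-en-1-one | CCCC1(SCCCS1)CC2=C(C)C(=O)[C@](C)(O)[C@@H](O)C2 | intermediate
23 | (5S,6R)-6-hydroxy-2,6-dimethyl-3-[(2-propyl-1,3-dithian-2-yl)methyl]-5-(triethylsilyloxy)cyclohex-2-en-1-one | CCCC1(SCCCS1)CC2=C(C)C(=O)[C@](C)(O)[C@@H](O[Si](CC)(CC)CC)C2 | intermediate
24 | orsellinic acid | Cc1cc(O)cc(O)c1C(=O)O | starting material
25 | tert-butyldimethylsilyl 2,4-bis[(tert-butyldimethylsilyl)oxy]-6-methylbenzoate | Cc1cc(O[Si](C)(C)C(C)(C)C)cc(O[Si](C)(C)C(C)(C)C)c1C(=O)O[Si](C)(C)C(C)(C)C | intermediate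
26 | 2,4-bis[(tert-butyldimethylsilyl)oxy]-6-methylbenzoyl chloride (not isolated) | Cc1cc(O[Si](C)(C)C(C)(C)C)cc(O[Si](C)(C)C(C)(C)C)c1C(=O)Cl | intermediate
27 | (1R,6S)-1,3-dimethyl-2-oxo-4-[(2-propyl-1,3-dithian-2-yl)methyl]-6-(triethylsilyloxy)cyclohex-3-en-1-yl 2,4-bis[(tert-butyldimethylsilyl)oxy]-6-methylbenzoate | CCCC1(SCCCS1)CC2=C(C)C(=O)[C@](C)(OC(=O)c3c(C)cc(O[Si](C)(C)C(C)(C)C)cc3O[Si](C)(C)C(C)(C)C)[C@@H](O[Si](CC)(CC)CC)C2 | intermediate
28 | (1R,6S)-1,3-dimethyl-2-oxo-4-(2-oxopentyl)-6-(triethylsilyloxy)cyclohex-3-en-1-yl 2,4-bis[(tert-butyldimethylsilyl)oxy]-6-methylbenzoate | CCCC(=O)CC1=C(C)C(=O)[C@](C)(OC(=O)c2c(C)cc(O[Si](C)(C)C(C)(C)C)cc2O[Si](C)(C)C(C)(C)C)[C@@H](O[Si](CC)(CC)CC)C1 | intermediate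
29 | talarophilone | CCCC(=O)CC1=C(C)C(=O)[C@](C)(OC(=O)c2c(C)cc(O)cc2O)[C@@H](O)C1 | target

Total steps: 18. Longest linear sequence: 15 steps (6 → 29 through steps 3 to 14 and 16 to 18).

Steps most likely to fail

Step 12.
- **What may go wrong.** The C3=C4 alkene may move into conjugation with C1 before the C–C bond forms. The Lewis acid may set off an acyloin-type 1,2-shift of the α-silyloxy aldehyde. Closure through a chelated transition state would give poor facial selectivity at C5.
- **Fallback, from 19 back to 21.** C4 is made the terminus of an electron-rich diene, and the ring is closed in the aldol manifold instead of the ene manifold. Soft enolisation (t-BuMe2SiOTf, Et3N, CH2Cl2, −78 °C) touches only the C1 ketone, since the aldehyde has no α-hydrogen. This gives the silyl dienol ether aldehyde F1. BF3·OEt2 at −78 °C, which cannot chelate, then brings about an intramolecular vinylogous Mukaiyama aldol addition. Attack through C2 would give a four-membered ring, so only attack through C4 is productive. The conjugated enone 21 is formed directly once the silyl group is lost.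

Step 16.
- **What may go wrong.** Acyl transfer between a tertiary carbinol and a di-ortho-substituted aroyl chloride may be very slow. Prolonged heating would then cause loss or migration of silyl groups, or an α-ketol shift.
- **Fallback, from 23 back to 29.** Ring B is built on the ester oxygen instead of being forced on as an acyl donor.
  1. Commercial 2,2,6-trimethyl-4H-1,3-dioxin-4-one is deprotonated (LiN(SiMe3)2) and C-acetylated with acetyl chloride to give 2,2-dimethyl-6-(2-oxopropyl)-4H-1,3-dioxin-4-one F2.
  2. The dianion of F2 (LiN(i-Pr)2, 2 equiv) is acetylated with N-methoxy-N-methylacetamide to give 2,2-dimethyl-6-(2,4-dioxopentyl)-4H-1,3-dioxin-4-one F3.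
  3. Heating F3 with 23 in toluene at 110 °C releases the linear, sterically undemanding acylketene F4. Tertiary alcohols trap such ketenes, and here this gives the 3,5,7-trioxooctanoate ester F5.
  4. Et3N followed by mild acid brings about aldol cyclisation and dehydration to the free-phenol orsellinate F6.
  5. Alkylative dithiane hydrolysis as in step 17 gives the C5 silyl ether of the target F7, and HF·pyridine as in step 18 gives 29.

Step 9.
- **What may go wrong.** Proton exchange between product and dienolate may lead to double methylation. Some alkylation may occur at the γ-carbon. The alkene may move into conjugation during the quench.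
- **Fallback, from 4 and 12 back to 17.** The methyl group is brought in with the allyl metal, so no enolate is needed.
  1. Commercial diethyl ethylidenemalonate is reduced with i-Bu2AlH to 2-ethylidenepropane-1,3-diol F8.
  2. F8 is converted (MsCl, Et3N; LiCl, DMF) into 1-chloro-2-(chloromethyl)but-2-ene F9.
  3. Alkylation of 4 with an excess of F9 gives 2-[2-(chloromethyl)but-2-en-1-yl]-2-propyl-1,3-dithiane F10, and either alkene geometry serves.
  4. Zn and LiCl convert F10 into the substituted allylzinc chloride F11.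
  5. F11 adds to 12 through its methyl-bearing γ-carbon (crotylation-type SE2' addition) to give the C2-methyl homoallylic alcohol F12.
  6. Dess–Martin oxidation of F12 as in step 8 gives 17.

Further compounds
F1 | step 12 | (2S)-3-[(tert-butyldimethylsilyl)oxy]-2,4-dimethyl-5-[(2-propyl-1,3-dithian-2-yl)methyl]-2-(triethylsilyloxy)hexa-3,5-dienal (same spatial arrangement at ring C6 as 19) | O=C[C@@](C)(O[Si](CC)(CC)CC)C(O[Si](C)(C)C(C)(C)C)=C(C)C(=C)CC1(CCC)SCCCS1
F2 | step 16 | 2,2-dimethyl-6-(2-oxopropyl)-4H-1,3-dioxin-4-one | CC(=O)CC1=CC(=O)OC(C)(C)O1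
F3 | step 16 | 2,2-dimethyl-6-(2,4-dioxopentyl)-4H-1,3-dioxin-4-one | CC(=O)CC(=O)CC1=CC(=O)OC(C)(C)O1
F4 | step 16 | 3,5,7-trioxooct-1-en-1-one (acylketene, formed and trapped in the flask) | CC(=O)CC(=O)CC(=O)C=C=O
F5 | step 16 | (1R,6S)-1,3-dimethyl-2-oxo-4-[(2-propyl-1,3-dithian-2-yl)methyl]-6-(triethylsilyloxy)cyclohex-3-en-1-yl 3,5,7-trioxooctanoate | CCCC1(SCCCS1)CC2=C(C)C(=O)[C@](C)(OC(=O)CC(=O)CC(=O)CC(C)=O)[C@@H](O[Si](CC)(CC)CC)C2
F6 | step 16 | (1R,6S)-1,3-dimethyl-2-oxo-4-[(2-propyl-1,3-dithian-2-yl)methyl]-6-(triethylsilyloxy)cyclohex-3-en-1-yl 2,4-dihydroxy-6-methylbenzoate | CCCC1(SCCCS1)CC2=C(C)C(=O)[C@](C)(OC(=O)c3c(C)cc(O)cc3O)[C@@H](O[Si](CC)(CC)CC)C2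
F7 | step 16 | (1R,6S)-1,3-dimethyl-2-oxo-4-(2-oxopentyl)-6-(triethylsilyloxy)cyclohex-3-en-1-yl 2,4-dihydroxy-6-methylbenzoate | CCCC(=O)CC1=C(C)C(=O)[C@](C)(OC(=O)c2c(C)cc(O)cc2O)[C@@H](O[Si](CC)(CC)CC)C1
F8 | step 9 | 2-ethylidenepropane-1,3-diol | CC=C(CO)CO
F9 | step 9 | 1-chloro-2-(chloromethyl)but-2-ene | CC=C(CCl)CCl
F10 | step 9 | 2-[2-(chloromethyl)but-2-en-1-yl]-2-propyl-1,3-dithiane (E/Z) | CCCC1(CC(CCl)=CC)SCCCS1
F11 | step 9 | {2-[(2-propyl-1,3-dithian-2-yl)methyl]but-2-en-1-yl}zinc chloride (formed and used in the flask) | CCCC1(CC(C[Zn]Cl)=CC)SCCCS1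
F12 | step 9 | (2R)-1-[(4-methoxybenzyl)oxy]-2,4-dimethyl-5-[(2-propyl-1,3-dithian-2-yl)methyl]-2-(triethylsilyloxy)hex-5-en-3-ol (epimers at C3 and C4) | CCCC1(CC(=C)C(C)C(O)[C@](C)(O[Si](CC)(CC)CC)COCc2ccc(OC)cc2)SCCCS1
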